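15.0 min: that is my estimate of what slow charging costs each delayed flask. You suspected it would cut side product a good deal, and I agree. Here is the quick number.

| flask | starting material | coupling partner | base | remark | time |
|---|---|---|---|---|---|
| zeta | 0.010 M | 0.012 M | 0.20 mM | run made earlier |  |
| alpha | 0.010 M | 0.012 M | 0.28 mM | run made earlier |  |
| epsilon | 0.010 M | 0.012 M | 0.44 mM | run made earlier |  |
| dusk | 0.010 M | 0.0120 M (fed, over 30 min) | 0.200 mM | all else is in the flask from the start; the feed brings no volume worth counting | 50 min |
| midnight | 0.010 M (in portions, 2, over 30 min) | 0.0120 M | 0.200 mM | first portion at the start, last at 30 min | 50 min |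
| dawn | 0.010 M | 0.0120 M | 0.200 mM | everything together at the start | 50 min |
| winter | 0.010 M (fed, over 30 min) | 0.0120 M | 0.200 mM | all else is in the flask from the start; the feed brings no volume worth counting | 50 min |

| run | time / min | side product / % | target / % |
|---|---|---|---|
| zeta | 4.00 | 0 | 0.8 |
| zeta | 6.00 | 0.1 | 1.3 |
| zeta | 12.0 | 0.1 | 1.4 |
| zeta | 20.0 | 1.0 | 3.5 |
| zeta | 30.0 | 4.2 | 10.7 |
| zeta | 50.0 | 19.7 | 37.4 |
| alpha | 6.00 | 0.5 | 1.5 |
| alpha | 12.0 | 0.2 | 1.5 |
| alpha | 20.0 | 1.1 | 2.2 |
| alpha | 25.0 | 1.7 | 3.0 |
| alpha | 30.0 | 2.9 | 4.9 |
| alpha | 40.0 | 6.6 | 13.5 |
| epsilon | 6.00 | 0.4 | 1.1 |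
| epsilon | 12.0 | 1.2 | 1.5 |
| epsilon | 20.0 | 1.1 | 1.8 |
| epsilon | 25.0 | 1.6 | 2.6 |
| epsilon | 30.0 | 2.7 | 3.5 |
| epsilon | 40.0 | 4.4 | 3.9 |

(standard deviation of a reading: 0.3 percentage points)

- percentages count the starting material that a species holds: one side product counts as two

- the flask with the highest amount of side product, in percent of the starting material charged ("all alike" if they lie within 1.5 percentage points) (dusk / midnight / dawn / winter / all alike)
- final side product, as a percentage of the starting material charged, in dusk
- final side product, as a percentage of the starting material charged, in midnight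
- final side product, as a percentage of the starting material charged, in dawn
- final side product, as a percentage of the starting material charged, in winter

1. Target in zeta stalls near 1.4% at 12.0 min, then climbs. More base pushes the climb later: at 40.0 min, target in alpha is 13.5%, higher than the 3.9% in epsilon. So I read autocatalysis after an induction period that base prolongs.

2. Dawn repeats the zeta recipe, so I take zeta's 19.7% for dawn.

3. Call d the lost time: the fraction of a charge still missing, summed over the run. I assume a rate first order in the delayed species, so it runs at the fraction present. A steady feed over 30 min misses on average half of its charge, so d is half of the feed time. Midnight misses half of its charge for the same 30 min, so its d is the same.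

4. At 50 min, dusk, midnight and winter should therefore stand where zeta stood at 35.0 min.

5. Zeta's side product goes from 4.2% at 30.0 min to 19.7% at 50.0 min. Geometric interpolation gives 6.18% at that time. I commit to that for dusk, midnight and winter, with dawn far higher.

The forecast, with “a delay of about 15 min”, puts dawn highest at 19.7%, and its 8.5%, 8% and 7.7% for dusk, midnight and winter stand above my figure.

The flasks give dawn highest at 19.5%, then dusk 7.01%, midnight 5.29% and winter 4.88%.

    base + released group ⇌ salt, settled at all times (K = 1.50 × 10⁶ M⁻¹)
    starting material + coupling partner + released group → target + 2 released group (k = 31.8 M⁻² s⁻¹)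
    coupling partner ⇌ dormant form (K = 0.830, k = 2.44 × 10⁻⁴ s⁻¹)
    starting material + coupling partner → target + released group (k = 0.00234 M⁻¹ s⁻¹)
    starting material + target → side product (k = 0.0433 M⁻¹ s⁻¹)

My 6.18% lies 0.83 percentage points under dusk and 1.3 points over winter. In winter, the half-life of starting material by the path with released group is 52 min at 50.0 min; by the direct path it is 8.4 h at the earlier moment of 15.2 min. At the later of those times, free base in winter stands at 0.063% of its charge, and salt at 2.00 × 10⁻⁴ M. Winter read at 80 min has, after d, an effective 65.0 min, past zeta's last reading at 50.0 min. Winter at that reading passes zeta's 19.7%: its side product stands at 26.9%.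

The numbers in the tables were generated by integration for substances that don't exist; noise was put on by code.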